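**Strategy.** All three flavan units are cut back to one protected monomer, because every C4 is either a leaving-group site (upper and middle units) or an oxygenated terminus (lower unit). Ring C of this monomer is made in one operation by an inverse-demand oxa-[4+2] cycloaddition. The heterodiene O1=C8a–C4a=C4 latent in ring A of a salicylaldehyde acetal (an α-methoxy o-quinone methide) takes up C2=C3 of the Z-enol acetate of a 4-oxygenated phenylacetaldehyde. This forms O1–C2, C3–C4 and the cis C2/C3/C4 triad under a chiral Brønsted acid. Bromine capping, a C4 thioether and acetoxonium chemistry then turn the monomer into upper, middle and lower units, joined by two 4β→6 arylations.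

Key step: step 3

Remarks and assumptions:
- Flavan numbering (O1, C2, C3, C4, C4a, C5 to C8, C8a) is used throughout; the units are called upper, middle and lower. "Epioritin" means (2R,3R)-2,3-cis-4′,7,8-trihydroxyflavan-3-ol.
- Compounds 1 and 3 are taken as commercial.
- The enantiomer of the phosphoramide catalyst in step 3 is defined as the one that leads to the 2R,3R series; a first run shows which this is.

Step 1
Reactants: 1 2,3,4-trihydroxybenzaldehyde
Product: 2 3,4-bis(benzyloxy)-2-hydroxybenzaldehyde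
Conditions: BnBr (2.05 equiv), K2CO3 (2.1 equiv), DMF, 0 °C to rt
Reagents that add atoms: benzyl bromide, BrCc1ccccc1
Why: Williamson etherification; the 2-OH is hydrogen-bonded to the formyl group and is the least nucleophilic, so the 4-OH and then the 3-OH should be alkylated and the 2-OH left free.

Step 2
Reactants: 3 1-(benzyloxy)-4-ethynylbenzene
Product: 4 (Z)-2-[4-(benzyloxy)phenyl]ethenyl acetate
Conditions: AcOH (1.5 equiv), [RuCl2(p-cymene)]2 (1 mol %), P(4-ClC6H4)3 (3 mol %), DMAP (4 mol %), toluene, 60 °C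
Reagents that add atoms: acetic acid, CC(=O)O
Why: ruthenium-catalysed anti-Markovnikov hydro-acyloxylation of a terminal alkyne via a ruthenium vinylidene; attack of acetate on the vinylidene α-carbon followed by protonolysis should give the Z-enol ester.

Step 3
Reactants: 2 3,4-bis(benzyloxy)-2-hydroxybenzaldehyde, 4 (Z)-2-[4-(benzyloxy)phenyl]ethenyl acetate
Product: 7 (2R,3R,4R)-7,8-bis(benzyloxy)-2-[4-(benzyloxy)phenyl]-4-methoxy-3,4-dihydro-2H-chromen-3-yl acetate, via dimethyl acetal 5 (not isolated), via o-quinone methide 6 (not isolated)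
Conditions: HC(OMe)3 (1.5 equiv), 3,3′-bis(2,4,6-triisopropylphenyl)-1,1′-binaphthyl-2,2′-diyl N-triflylphosphoramide (5 mol %, the one enantiomer that gives 7), 5 Å MS, toluene, rt; then 4 (1.5 equiv), −30 °C
Reagents that add atoms: trimethyl orthoformate, COC(OC)OC
Why: Proposed new method: the acid converts 2 and the orthoformate into acetal 5, which loses methanol to the E-configured α-methoxy o-quinone methide 6, held as a hydrogen-bonded ion pair with the chiral phosphoramide; 6 (4π, O1=C8a–C4a=C4) and the enol acetate 4 (2π, C3=C2) then combine in an asynchronous inverse-electron-demand oxa-[4+2] cycloaddition in which the C3–C4 bond leads and O1 closes onto the developing 4-benzyloxybenzylic centre C2. The closest known reaction types are the acid-catalysed three-component salicylaldehyde/orthoformate/styrene synthesis of 4-alkoxyflavans and the chiral-Brønsted-acid-catalysed [4+2] cycloadditions of o-quinone methides with styrenes and, intramolecularly, of salicylaldehyde-derived alkoxy o-quinone methides with tethered alkenes; new here are the β-acyloxystyrene as 2π partner and the intermolecular asymmetric version. Ring C is closed in the cycloaddition mode itself (six-membered transition state, suprafacial on both partners). C2 and C3 should come out cis because the Z geometry of 4 is carried over, C4 cis to both because aryl and acetoxy lie endo to the E-quinone methide, and the absolute configuration (2R,3R) is set by the chiral counter-anion shielding one face of 6. The step needs regioselectivity (C3 to C4, aryl carbon to O1), secured because the 4-benzyloxyphenyl group and not the cross-conjugated acetoxy oxygen stabilises the charge building up at C2, and it needs retention of the Z geometry, favoured by the weak acid and low temperature that keep the pathway concerted. The C4 configuration has no later consequence, since C4 is ionised in every further use of 7.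

Step 4
Reactants: 7 (2R,3R,4R)-7,8-bis(benzyloxy)-2-[4-(benzyloxy)phenyl]-4-methoxy-3,4-dihydro-2H-chromen-3-yl acetate
Product: 8 (2R,3R,4R)-7,8-bis(benzyloxy)-2-[4-(benzyloxy)phenyl]-6-bromo-4-methoxy-3,4-dihydro-2H-chromen-3-yl acetate
Conditions: NBS (1.05 equiv), CH2Cl2, −40 °C to 0 °C, dark
Reagents that add atoms: N-bromosuccinimide, O=C1CCC(=O)N1Br
Why: electrophilic aromatic bromination at C6, the most electron-rich free position (ortho to the 7-benzyloxy group, para to O1); the bromine blocks this nucleophilic site during chain assembly and is removed in the last step.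

Step 5
Reactants: 7 (2R,3R,4R)-7,8-bis(benzyloxy)-2-[4-(benzyloxy)phenyl]-4-methoxy-3,4-dihydro-2H-chromen-3-yl acetate
Product: 9 (2R,3S,4S)-7,8-bis(benzyloxy)-2-[4-(benzyloxy)phenyl]-4-[(2,6-dimethylphenyl)sulfanyl]-3,4-dihydro-2H-chromen-3-yl acetate
Conditions: 2,6-Me2C6H3SH (3 equiv), BF3·OEt2 (0.2 equiv), CH2Cl2, −78 °C to −30 °C
Reagents that add atoms: 2,6-dimethylbenzenethiol, Cc1cccc(C)c1S
Why: SN1 thiolysis at C4 through the flavan-4-yl cation (stabilised by the 7-benzyloxy group and O1); the participating 3-acetate on the α face directs the thiol to the β face (3,4-trans), and the excess thiol should outrun self-arylation.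

Step 6
Reactants: 7 (2R,3R,4R)-7,8-bis(benzyloxy)-2-[4-(benzyloxy)phenyl]-4-methoxy-3,4-dihydro-2H-chromen-3-yl acetate
Product: 12 (2R,3S,4R)-7,8-bis(benzyloxy)-2-[4-(benzyloxy)phenyl]-3,4-dihydro-2H-chromene-3,4-diyl diacetate, via acetoxonium triflate 10 (not isolated), via hydroxy acetate 11 (not isolated)
Conditions: Me3SiOTf (1.1 equiv), CH2Cl2 (0.01 M), −78 °C, 10 min; H2O/THF, −78 °C to 0 °C; then pyridine, Ac2O, DMAP (cat.), 0 °C to rt
Reagents that add atoms: water, O; acetic anhydride, CC(=O)OC(C)=O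
Why: Woodward-type cis-hydroxylation by neighbouring-group participation; anhydrous ionisation of C4–OMe lets the 3-acetoxy carbonyl oxygen close the cis-fused 2-methyl-1,3-dioxolan-2-ylium ion 10 on the α face, water adds to the dioxolanylium carbon and the ortho acid collapses to the cis hydroxy acetate 11 (C4–O α, dictated by C3), which is acetylated in the same flask.

Step 7
Reactants: 8 (2R,3R,4R)-7,8-bis(benzyloxy)-2-[4-(benzyloxy)phenyl]-6-bromo-4-methoxy-3,4-dihydro-2H-chromen-3-yl acetate, 9 (2R,3S,4S)-7,8-bis(benzyloxy)-2-[4-(benzyloxy)phenyl]-4-[(2,6-dimethylphenyl)sulfanyl]-3,4-dihydro-2H-chromen-3-yl acetate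
Product: 13 3-O-acetyl-7,8,4′-tri-O-benzyl-6-bromoepioritin-(4β→6)-[3-O-acetyl-7,8,4′-tri-O-benzyl-4β-(2,6-dimethylphenylsulfanyl)epioritin]
Conditions: Me3SiOTf (0.2 equiv), 4 Å MS, CH2Cl2, −78 °C; 9 (1.3 equiv)
Reagents that add atoms: none
Why: Friedel–Crafts-type flavan-4-yl arylation; the oxophilic silyl triflate ionises C4–OMe of 8 but not the hindered thioether of 9, C6 of 9 is the nucleophilic site (the doubly flanked 8-benzyloxy group is twisted out of conjugation, so C5 stays unreactive), attack anti to the participating 3-acetate gives the 4β (3,4-trans) bond, and the bromine on 8 prevents self-condensation.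

Step 8
Reactants: 13 3-O-acetyl-7,8,4′-tri-O-benzyl-6-bromoepioritin-(4β→6)-[3-O-acetyl-7,8,4′-tri-O-benzyl-4β-(2,6-dimethylphenylsulfanyl)epioritin], 12 (2R,3S,4R)-7,8-bis(benzyloxy)-2-[4-(benzyloxy)phenyl]-3,4-dihydro-2H-chromene-3,4-diyl diacetate
Product: 14 3-O-acetyl-7,8,4′-tri-O-benzyl-6-bromoepioritin-(4β→6)-(3-O-acetyl-7,8,4′-tri-O-benzylepioritin)-(4β→6)-(3,4-di-O-acetyl-7,8,4′-tri-O-benzylepioritin-4α-ol)
Conditions: AgBF4 (2 equiv), 2,6-di-tert-butyl-4-methylpyridine (2 equiv), 4 Å MS, CH2Cl2/THF, −40 °C to 0 °C, dark; 12 (1.5 equiv)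
Reagents that add atoms: none
Why: silver-assisted (thiophilic) ionisation of the C4 thioether gives the middle-unit flavan-4-yl cation, which arylates C6 of 12 anti to its 3-acetate (4β); the soft activator and hindered base should leave the benzylic 4-acetate of the lower unit un-ionised, and neither 13 nor 14 offers another reactive nucleophilic position.

Step 9
Reactants: 14 3-O-acetyl-7,8,4′-tri-O-benzyl-6-bromoepioritin-(4β→6)-(3-O-acetyl-7,8,4′-tri-O-benzylepioritin)-(4β→6)-(3,4-di-O-acetyl-7,8,4′-tri-O-benzylepioritin-4α-ol)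
Product: 15 7,8,4′-tri-O-benzyl-6-bromoepioritin-(4β→6)-(7,8,4′-tri-O-benzylepioritin)-(4β→6)-(7,8,4′-tri-O-benzylepioritin-4α-ol)
Conditions: K2CO3 (0.5 equiv), MeOH/THF, rt
Reagents that add atoms: none
Why: base-catalysed transesterification (Zemplén-type methanolysis) at the acyl carbons should remove the four acetates with retention at every carbinol centre, including the benzylic C4 of the lower unit.

Step 10
Reactants: 15 7,8,4′-tri-O-benzyl-6-bromoepioritin-(4β→6)-(7,8,4′-tri-O-benzylepioritin)-(4β→6)-(7,8,4′-tri-O-benzylepioritin-4α-ol)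
Product: 16 epioritin-(4β→6)-epioritin-(4β→6)-epioritin-4α-ol (CNP0140823.1)
Conditions: H2 (1 atm), Pd(OH)2/C, NaHCO3 (1.5 equiv), THF/MeOH/H2O, rt; filtration under argon, Sephadex LH-20
Reagents that add atoms: none
Why: hydrogenolysis of the nine aryl benzyl ethers and hydrodebromination at C6 in one operation; the buffered neutral medium traps HBr and should spare the benzylic C4–OH, the C2–O1 bonds and the interflavan bonds, which are cleaved far more slowly than aryl benzyl ethers.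

**Compound list**

1 | 2,3,4-trihydroxybenzaldehyde | O=Cc1ccc(O)c(O)c1O | starting material
2 | 3,4-bis(benzyloxy)-2-hydroxybenzaldehyde | O=Cc1ccc(OCc2ccccc2)c(OCc2ccccc2)c1O | intermediate
3 | 1-(benzyloxy)-4-ethynylbenzene | C#Cc1ccc(OCc2ccccc2)cc1 | starting material
4 | (Z)-2-[4-(benzyloxy)phenyl]ethenyl acetate | CC(=O)O/C=C\c1ccc(OCc2ccccc2)cc1 | intermediate
5 | 2,3-bis(benzyloxy)-6-(dimethoxymethyl)phenol | COC(OC)c1ccc(OCc2ccccc2)c(OCc2ccccc2)c1O | intermediate
6 | (6E)-2,3-bis(benzyloxy)-6-(methoxymethylidene)cyclohexa-2,4-dien-1-one | CO/C=C1\C=CC(OCc2ccccc2)=C(OCc2ccccc2)C1=O | intermediate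
7 | (2R,3R,4R)-7,8-bis(benzyloxy)-2-[4-(benzyloxy)phenyl]-4-methoxy-3,4-dihydro-2H-chromen-3-yl acetate (all-cis) | c1cc2c(c(OCc3ccccc3)c1OCc1ccccc1)O[C@H](c1ccc(OCc3ccccc3)cc1)[C@H](OC(C)=O)[C@@H]2OC | intermediate
8 | (2R,3R,4R)-7,8-bis(benzyloxy)-2-[4-(benzyloxy)phenyl]-6-bromo-4-methoxy-3,4-dihydro-2H-chromen-3-yl acetate | Brc1cc2c(c(OCc3ccccc3)c1OCc1ccccc1)O[C@H](c1ccc(OCc3ccccc3)cc1)[C@H](OC(C)=O)[C@@H]2OC | intermediate
9 | (2R,3S,4S)-7,8-bis(benzyloxy)-2-[4-(benzyloxy)phenyl]-4-[(2,6-dimethylphenyl)sulfanyl]-3,4-dihydro-2H-chromen-3-yl acetate (2,3-cis, 3,4-trans) | c1cc2c(c(OCc3ccccc3)c1OCc1ccccc1)O[C@H](c1ccc(OCc3ccccc3)cc1)[C@H](OC(C)=O)[C@H]2Sc1c(C)cccc1C | intermediate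
10 | cis-fused 2-methyl-1,3-dioxolan-2-ylium (acetoxonium) triflate bridging O3 and O4 of the 7,8,4′-tri-O-benzyl flavan on the α face | c1cc2c(c(OCc3ccccc3)c1OCc1ccccc1)O[C@H](c1ccc(OCc3ccccc3)cc1)[C@@H]1OC(C)=[O+][C@H]21.[O-]S(=O)(=O)C(F)(F)F | intermediate
11 | (2R,3R,4R)-7,8-bis(benzyloxy)-2-[4-(benzyloxy)phenyl]-4-hydroxy-3,4-dihydro-2H-chromen-3-yl acetate (all-cis) | c1cc2c(c(OCc3ccccc3)c1OCc1ccccc1)O[C@H](c1ccc(OCc3ccccc3)cc1)[C@H](OC(C)=O)[C@@H]2O | intermediate
12 | (2R,3S,4R)-7,8-bis(benzyloxy)-2-[4-(benzyloxy)phenyl]-3,4-dihydro-2H-chromene-3,4-diyl diacetate (all-cis) | c1cc2c(c(OCc3ccccc3)c1OCc1ccccc1)O[C@H](c1ccc(OCc3ccccc3)cc1)[C@H](OC(C)=O)[C@@H]2OC(C)=O | intermediate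
13 | 3-O-acetyl-7,8,4′-tri-O-benzyl-6-bromoepioritin-(4β→6)-[3-O-acetyl-7,8,4′-tri-O-benzyl-4β-(2,6-dimethylphenylsulfanyl)epioritin] | c9ccccc9COc1ccc([C@H]2Oc3c(cc(Br)c(OCc9ccccc9)c3OCc3ccccc3)[C@H](c3cc4c(c(OCc9ccccc9)c3OCc3ccccc3)O[C@H](c3ccc(OCc9ccccc9)cc3)[C@H](OC(C)=O)[C@H]4Sc3c(C)cccc3C)[C@H]2OC(C)=O)cc1 | intermediate
14 | 3-O-acetyl-7,8,4′-tri-O-benzyl-6-bromoepioritin-(4β→6)-(3-O-acetyl-7,8,4′-tri-O-benzylepioritin)-(4β→6)-(3,4-di-O-acetyl-7,8,4′-tri-O-benzylepioritin-4α-ol) | c9ccccc9COc1ccc([C@H]2Oc3c(cc(Br)c(OCc9ccccc9)c3OCc3ccccc3)[C@H](c3cc4c(c(OCc9ccccc9)c3OCc3ccccc3)O[C@H](c3ccc(OCc9ccccc9)cc3)[C@H](OC(C)=O)[C@H]4c3cc4c(c(OCc9ccccc9)c3OCc3ccccc3)O[C@H](c3ccc(OCc9ccccc9)cc3)[C@H](OC(C)=O)[C@@H]4OC(C)=O)[C@H]2OC(C)=O)cc1 | intermediate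
15 | 7,8,4′-tri-O-benzyl-6-bromoepioritin-(4β→6)-(7,8,4′-tri-O-benzylepioritin)-(4β→6)-(7,8,4′-tri-O-benzylepioritin-4α-ol) | c9ccccc9COc1ccc([C@H]2Oc3c(cc(Br)c(OCc9ccccc9)c3OCc3ccccc3)[C@H](c3cc4c(c(OCc9ccccc9)c3OCc3ccccc3)O[C@H](c3ccc(OCc9ccccc9)cc3)[C@H](O)[C@H]4c3cc4c(c(OCc9ccccc9)c3OCc3ccccc3)O[C@H](c3ccc(OCc9ccccc9)cc3)[C@H](O)[C@@H]4O)[C@H]2O)cc1 | intermediate
16 | epioritin-(4β→6)-epioritin-(4β→6)-epioritin-4α-ol; all units 2R,3R (2,3-cis), both interflavan bonds 3,4-trans, lower unit 3,4-cis diol | Oc1ccc([C@H]2Oc3c(ccc(O)c3O)[C@H](c3cc4c(c(O)c3O)O[C@H](c3ccc(O)cc3)[C@H](O)[C@H]4c3cc4c(c(O)c3O)O[C@H](c3ccc(O)cc3)[C@H](O)[C@@H]4O)[C@H]2O)cc1 | target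

**Step count.** Total: 10 steps. Longest linear sequence: 7 steps (steps 1, 3, 4 or 5, 7, 8, 9, 10).

**Steps most likely to fail**

Step 3 (proposed new method). Three processes may defeat it:
- the weakly nucleophilic enol acetate may react too slowly, so that the quinone methide reacts with itself or with phenol 5;
- the Z geometry may be lost, by acid-mediated isomerisation of 4 or by a stepwise cationic pathway, giving the 2,3-trans series;
- the chiral acid may discriminate the two faces poorly.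

The fallback uses known chemistry, sets out from 2 and comes back to the route at 9, 12 and 13. Aldehyde 2 and (E)-3-[4-(benzyloxy)phenyl]prop-2-enal are joined in the established aminocatalytic oxa-Michael/aldol/dehydration domino (α,α-diphenylprolinol trimethylsilyl ether, 2-nitrobenzoic acid, toluene). This gives (2R)-7,8-bis(benzyloxy)-2-[4-(benzyloxy)phenyl]-2H-chromene-3-carbaldehyde F1, again closing O1–C2 and C3–C4 in one operation. Baeyer–Villiger oxidation of the enal (H2O2, catalytic bis(2-nitrophenyl) diselenide) gives (2R)-7,8-bis(benzyloxy)-2-[4-(benzyloxy)phenyl]-2H-chromen-3-yl formate F2. Brief K2CO3/MeOH at 0 °C gives (2R)-7,8-bis(benzyloxy)-2-[4-(benzyloxy)phenyl]-2H-chromen-3(4H)-one F3. This is reduced at once with Li[HB(sec-Bu)3] at −78 °C, hydride entering anti to the 2-aryl group, to (2R,3R)-7,8-bis(benzyloxy)-2-[4-(benzyloxy)phenyl]-3,4-dihydro-2H-chromen-3-ol F4. DDQ/MeOH introduces the 4β-methoxy group, giving (2R,3R,4S)-7,8-bis(benzyloxy)-2-[4-(benzyloxy)phenyl]-4-methoxy-3,4-dihydro-2H-chromen-3-ol F5. Ac2O/pyridine gives (2R,3R,4S)-7,8-bis(benzyloxy)-2-[4-(benzyloxy)phenyl]-4-methoxy-3,4-dihydro-2H-chromen-3-yl acetate F6, the C4 epimer of 7. F6 takes the place of 7 in steps 4 to 6. Steps 5 and 6 give 9 and 12 themselves, because C4 is re-set in both. Step 4 gives (2R,3R,4S)-7,8-bis(benzyloxy)-2-[4-(benzyloxy)phenyl]-6-bromo-4-methoxy-3,4-dihydro-2H-chromen-3-yl acetate F7, which gives 13 in step 7.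

Step 6. Water may capture the open C4 cation directly from the β face (3,4-trans) instead of through the acetoxonium ion, and intermolecular arylation may set in before the quench. The fallback sets out from 7 and comes back at 11 (acetylated to 12 as in step 6). Compound 7 is solvolysed in wet THF with catalytic CF3CO2H to (2R,3R,4S)-7,8-bis(benzyloxy)-2-[4-(benzyloxy)phenyl]-4-hydroxy-3,4-dihydro-2H-chromen-3-yl acetate F8; its C4 epimer serves equally. Dess–Martin periodinane gives (2R,3S)-7,8-bis(benzyloxy)-2-[4-(benzyloxy)phenyl]-4-oxo-3,4-dihydro-2H-chromen-3-yl acetate F9. NaBH4 in MeOH/THF at −40 °C then delivers hydride anti to the axial 3-acetoxy group, which should give the all-cis hydroxy acetate 11.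

Step 8. The silver salt may ionise the lower-unit benzylic acetate and scramble chains, the hindered thioether may ionise sluggishly, or arylation may go to C5. The fallback drops the thioether and silver; it sets out from 12, 7 and 8 and comes back at 15. K2CO3/MeOH converts 12 into (2R,3R,4R)-7,8-bis(benzyloxy)-2-[4-(benzyloxy)phenyl]-3,4-dihydro-2H-chromene-3,4-diol F10. 1,1′-Carbonyldiimidazole converts this into the all-cis 3,4-O-carbonyl derivative (cyclic carbonate) F11, whose C4–O bond silyl triflates should no longer ionise. F11 (3 equiv) is arylated by 7 under catalytic Me3SiOTf at −78 °C to 3-O-acetyl-7,8,4′-tri-O-benzylepioritin-(4β→6)-(7,8,4′-tri-O-benzylepioritin-4α-ol 3,4-carbonate) F12. F12 is arylated in the same way by bromo-capped 8 at the free C6 of its upper unit to 3-O-acetyl-7,8,4′-tri-O-benzyl-6-bromoepioritin-(4β→6)-(3-O-acetyl-7,8,4′-tri-O-benzylepioritin)-(4β→6)-(7,8,4′-tri-O-benzylepioritin-4α-ol 3,4-carbonate) F13. K2CO3/MeOH then removes the two acetates and the carbonate to give 15.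

**Further compounds**

F1 | step 3 | (2R)-7,8-bis(benzyloxy)-2-[4-(benzyloxy)phenyl]-2H-chromene-3-carbaldehyde | c1cc2c(c(OCc3ccccc3)c1OCc1ccccc1)O[C@H](c1ccc(OCc3ccccc3)cc1)C(C=O)=C2
F2 | step 3 | (2R)-7,8-bis(benzyloxy)-2-[4-(benzyloxy)phenyl]-2H-chromen-3-yl formate | c1cc2c(c(OCc3ccccc3)c1OCc1ccccc1)O[C@H](c1ccc(OCc3ccccc3)cc1)C(OC=O)=C2
F3 | step 3 | (2R)-7,8-bis(benzyloxy)-2-[4-(benzyloxy)phenyl]-2H-chromen-3(4H)-one | c1cc2c(c(OCc3ccccc3)c1OCc1ccccc1)O[C@H](c1ccc(OCc3ccccc3)cc1)C(=O)C2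
F4 | step 3 | (2R,3R)-7,8-bis(benzyloxy)-2-[4-(benzyloxy)phenyl]-3,4-dihydro-2H-chromen-3-ol | c1cc2c(c(OCc3ccccc3)c1OCc1ccccc1)O[C@H](c1ccc(OCc3ccccc3)cc1)[C@H](O)C2
F5 | step 3 | (2R,3R,4S)-7,8-bis(benzyloxy)-2-[4-(benzyloxy)phenyl]-4-methoxy-3,4-dihydro-2H-chromen-3-ol | c1cc2c(c(OCc3ccccc3)c1OCc1ccccc1)O[C@H](c1ccc(OCc3ccccc3)cc1)[C@H](O)[C@H]2OC
F6 | step 3 | (2R,3R,4S)-7,8-bis(benzyloxy)-2-[4-(benzyloxy)phenyl]-4-methoxy-3,4-dihydro-2H-chromen-3-yl acetate | c1cc2c(c(OCc3ccccc3)c1OCc1ccccc1)O[C@H](c1ccc(OCc3ccccc3)cc1)[C@H](OC(C)=O)[C@H]2OC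
F7 | step 3 | (2R,3R,4S)-7,8-bis(benzyloxy)-2-[4-(benzyloxy)phenyl]-6-bromo-4-methoxy-3,4-dihydro-2H-chromen-3-yl acetate | Brc1cc2c(c(OCc3ccccc3)c1OCc1ccccc1)O[C@H](c1ccc(OCc3ccccc3)cc1)[C@H](OC(C)=O)[C@H]2OC
F8 | step 6 | (2R,3R,4S)-7,8-bis(benzyloxy)-2-[4-(benzyloxy)phenyl]-4-hydroxy-3,4-dihydro-2H-chromen-3-yl acetate | c1cc2c(c(OCc3ccccc3)c1OCc1ccccc1)O[C@H](c1ccc(OCc3ccccc3)cc1)[C@H](OC(C)=O)[C@H]2O
F9 | step 6 | (2R,3S)-7,8-bis(benzyloxy)-2-[4-(benzyloxy)phenyl]-4-oxo-3,4-dihydro-2H-chromen-3-yl acetate | c1cc2c(c(OCc3ccccc3)c1OCc1ccccc1)O[C@H](c1ccc(OCc3ccccc3)cc1)[C@H](OC(C)=O)C2=O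
F10 | step 8 | (2R,3R,4R)-7,8-bis(benzyloxy)-2-[4-(benzyloxy)phenyl]-3,4-dihydro-2H-chromene-3,4-diol | c1cc2c(c(OCc3ccccc3)c1OCc1ccccc1)O[C@H](c1ccc(OCc3ccccc3)cc1)[C@H](O)[C@@H]2O
F11 | step 8 | all-cis 3,4-O-carbonyl derivative (cyclic carbonate) of F10 | c1cc2c(c(OCc3ccccc3)c1OCc1ccccc1)O[C@H](c1ccc(OCc3ccccc3)cc1)[C@@H]1OC(=O)O[C@H]21
F12 | step 8 | 3-O-acetyl-7,8,4′-tri-O-benzylepioritin-(4β→6)-(7,8,4′-tri-O-benzylepioritin-4α-ol 3,4-carbonate) | c9ccccc9COc1ccc([C@H]2Oc3c(ccc(OCc9ccccc9)c3OCc3ccccc3)[C@H](c3cc4c(c(OCc9ccccc9)c3OCc3ccccc3)O[C@H](c3ccc(OCc9ccccc9)cc3)[C@@H]3OC(=O)O[C@H]43)[C@H]2OC(C)=O)cc1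
F13 | step 8 | 3-O-acetyl-7,8,4′-tri-O-benzyl-6-bromoepioritin-(4β→6)-(3-O-acetyl-7,8,4′-tri-O-benzylepioritin)-(4β→6)-(7,8,4′-tri-O-benzylepioritin-4α-ol 3,4-carbonate) | c9ccccc9COc1ccc([C@H]2Oc3c(cc(Br)c(OCc9ccccc9)c3OCc3ccccc3)[C@H](c3cc4c(c(OCc9ccccc9)c3OCc3ccccc3)O[C@H](c3ccc(OCc9ccccc9)cc3)[C@H](OC(C)=O)[C@H]4c3cc4c(c(OCc9ccccc9)c3OCc3ccccc3)O[C@H](c3ccc(OCc9ccccc9)cc3)[C@@H]3OC(=O)O[C@H]43)[C@H]2OC(C)=O)cc1
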